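Work out how many monomer units fall to each chain in these two flasks, starting from the charges and the birch run.

| setting | birch | Monday's | Thursday's |
|---|---|---|---|
| free monomer | 0.13 M | 0.20 M | 0.20 M |
| initiator | 5 mM | 5.0 mM | 1.5 mM |
| remark | run made earlier |  |  |
| time |  | 6.0 h | 6.0 h |

birch run (percent of the free monomer charged)

| time / min | monomer in chains / % | free monomer / % |
|---|---|---|
| 10.0 | 0.7 | 97.3 |
| 25.0 | 10.8 | 87.2 |
| 50.0 | 32.7 | 66.6 |
| 80.0 | 56.4 | 42.4 |

(standard deviation of a reading: 1 percentage point)

1. which of the two ends with the longer chains by the average number of monomer units in a chain (chains begun, living or dead) ("neither" if they lie within 10%) (Monday's / Thursday's / neither)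
2. average number of monomer units in a chain (chains begun, living or dead) at the end, Monday's
3. average number of monomer units in a chain (chains begun, living or dead) at the end, Thursday's

- the average divides the monomer in chains by the number of chains begun, living and dead together
- the earlier runs do not show the number of chains; that part of a forecast is a guess
- no earlier run changes the charge of initiator; that part of a forecast is a guess

Divide the free monomer charged by the initiator charged. This gives R, which is 40.0 for Monday's and 133 for Thursday's. R is the number of monomer units per chain if each initiator begins one chain and the free monomer ends up in chains, the target degree of polymerisation.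

Is one number enough? R takes the free monomer as used up, so test that on the birch run. Its free monomer fell to 42.4% by 80.0 min, a mean decay rate of 0.0107 min⁻¹, but the last interval gives 0.0151 min⁻¹, which is faster, so the mean runs low. At that mean rate I reckon Monday's at 97.9% reacted by 6.0 h, so I keep R as my length for Monday's. If the rate follows the initiator, which is my guess, I reckon Thursday's at 68.6% reacted by 6.0 h from the mean rate and 80.3% from the last. My Thursday's length is therefore 91.5 to 107, still longer than Monday's R. This tests the use of free monomer, but the count of chains in R stays a guess.

The forecast gives Thursday's, with 40 for Monday's and 107 for Thursday's, and warns: “Chain count and initiator scaling are guesses.”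

The flask gives Thursday's, with 88.4 for Monday's and 197 for Thursday's.

    free monomer + initiator → living end + monomer in chains (k = 0.00115 M⁻¹ s⁻¹)
    initiator + monomer in chains → spent initiator (k = 0.00547 M⁻¹ s⁻¹)
    free monomer + living end → monomer in chains + living end, rate k3*[living end]*[free monomer] (k = 0.145 M⁻¹ s⁻¹)
    free monomer → uncatalysed product (k = 5.37 × 10⁻⁶ s⁻¹)

Monday's ends at 2.21 times R, and Thursday's at 1.48 times R. At 6.00 h in Monday's, living ends stand at 0.00217 M, which is 43.5% of the initiator charged, while spent initiator stands at 2.83 mM. A neighbour of Thursday's, charged with 0.80 M of free monomer, has R of 533 and ends at a length of 646, which is 1.21 times R.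

All runs are calculated for an exercise.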